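**Plan**
- Retrosynthetic cuts: the two side-chain ketones come from ozonolysis of a 2,6,6-trimethylcyclohexene; the ester from a CH2OH group; the saturated C4–C5 unit and the two-carbon link at C6 from a ring alkene and an alkyne (diimide).
- The C5–C6 bond of the 1,2-dioxane is cut as a ring contraction of a 1,2,4-trioxepane. The trioxepane comes from an ynone and a 3-hydroperoxy alkanol; C3–OO comes from an oxetane opening, and C2–C3 from an aldol reaction.
- Forward order: the seven-membered cyclic peroxyketal is built first (O–C6 bonds), then contracted to the six-membered peroxide ring (C5–C6 bond); the ketones are unveiled last.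
- Enabling feature: C6 is a fully substituted carbon bearing the peroxide oxygen, so it can be a peroxycarbenium ion; C4–C5 is unsubstituted, so it can be carried as a (Z)-vinylsilane; the C1 oxygen of the propionate arm can serve as the ketal leaving group.
- Stereochemistry: C2 and C3 come from an Evans syn-aldol reaction; C3 is inverted to the anti array by SN2-type perhydrolysis of the oxetane; C6 is set relative to C3 in the ring contraction.

Key step: step 9

Remark: 17 is carried as the mixture of its two epimers at the ketal carbon, and 25 and 26 have an undefined ketal centre, so their SMILES leave these centres open.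

**Route**

Step 1
Reactants: 1 β-cyclocitral (2,6,6-trimethylcyclohex-1-ene-1-carbaldehyde)
Product: 2 2-(2,2-dibromoethenyl)-1,3,3-trimethylcyclohex-1-ene
Conditions: CBr4, PPh3, Zn, CH2Cl2, 0 °C → rt
Reagents that add atoms: carbon tetrabromide, BrC(Br)(Br)Br
Why: Corey–Fuchs dibromo-olefination, in which the ylide Ph3P=CBr2 formed in the flask should convert the non-enolisable aldehyde into the 1,1-dibromoalkene.

Step 2
Reactants: 2 2-(2,2-dibromoethenyl)-1,3,3-trimethylcyclohex-1-ene; 3 N-methoxy-N-methylacetamide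
Product: 6 4-(2,6,6-trimethylcyclohex-1-en-1-yl)but-3-yn-2-one, via lithium acetylide 4 (not isolated), via Weinreb chelate 5 (not isolated)
Conditions: n-BuLi (2.1 equiv), THF, −78 → 0 °C; then 3, −78 → 0 °C; aq. NH4Cl
Reagents that add atoms: none
Why: Second stage of the Corey–Fuchs sequence (Br/Li exchange, α-elimination and deprotonation) gives the acetylide, which acylates the Weinreb amide through a stable chelate so that the ynone is released only on work-up.

Step 3
Reactants: 7 (S)-4-benzyl-3-propanoyl-1,3-oxazolidin-2-one; 8 3-(trimethylsilyl)prop-2-ynal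
Product: 11 (S)-4-benzyl-3-[(2S,3S)-3-hydroxy-2-methyl-5-(trimethylsilyl)pent-4-ynoyl]-1,3-oxazolidin-2-one, via boron enolate 9 (not isolated), via boron aldolate 10 (not isolated)
Conditions: n-Bu2BOTf, i-Pr2NEt, CH2Cl2, 0 °C; then 8, −78 → 0 °C; pH 7 buffer, MeOH, 30% H2O2
Reagents that add atoms: none
Why: Evans syn-aldol reaction, in which the (Z)-boron enolate adds through a closed chair transition state with one enolate face shielded by the benzyl group of the auxiliary, which should set C2 and C3 (syn) together.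

Step 4
Reactants: 11 (S)-4-benzyl-3-[(2S,3S)-3-hydroxy-2-methyl-5-(trimethylsilyl)pent-4-ynoyl]-1,3-oxazolidin-2-one
Product: 12 (2R,3S)-2-methyl-5-(trimethylsilyl)pent-4-yne-1,3-diol
Conditions: LiBH4, MeOH (1 equiv), THF, 0 °C
Reagents that add atoms: none
Why: Reductive removal of the auxiliary (hydride attack at the exocyclic imide carbonyl) should give the syn-1,3-diol without touching the stereocentres or the silylalkyne.

Step 5
Reactants: 12 (2R,3S)-2-methyl-5-(trimethylsilyl)pent-4-yne-1,3-diol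
Product: 13 (2R,3S,4Z)-2-methyl-5-(trimethylsilyl)pent-4-ene-1,3-diol
Conditions: H2 (1 atm), Pd/CaCO3 poisoned with Pb(OAc)2, quinoline, EtOAc, rt
Reagents that add atoms: none
Why: Lindlar-type syn-semihydrogenation of the silylalkyne should stop at the (Z)-vinylsilane, the alkene geometry that the key step needs.

Step 6
Reactants: 13 (2R,3S,4Z)-2-methyl-5-(trimethylsilyl)pent-4-ene-1,3-diol
Product: 15 (2S,3R)-3-methyl-2-[(Z)-2-(trimethylsilyl)ethenyl]oxetane (cis), via primary tosylate 14 (not isolated)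
Conditions: n-BuLi (1.0 equiv), THF, 0 °C; TsCl (1.0 equiv); n-BuLi (1.0 equiv), 0 → 60 °C
Reagents that add atoms: none
Why: One-flask Williamson oxetane synthesis, in which the less hindered primary alkoxide is sulfonylated first and the secondary allylic alkoxide then closes the four-membered ring (4-exo-tet) with retention at the carbinol carbon.

Step 7
Reactants: 15 (2S,3R)-3-methyl-2-[(Z)-2-(trimethylsilyl)ethenyl]oxetane
Product: 16 (2R,3R,4Z)-3-hydroperoxy-2-methyl-5-(trimethylsilyl)pent-4-en-1-ol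
Conditions: H2O2 (anhydrous, in Et2O, excess), TMSOTf (0.2 equiv), Et2O, −78 → −20 °C
Reagents that add atoms: hydrogen peroxide, OO
Why: Lewis-acid-catalysed perhydrolysis of an oxetane, in which H2O2 should open the activated allylic C–O bond in an SN2-like way with inversion, turning the syn array into the anti hydroperoxy alcohol and freeing the primary hydroxyl.

Step 8
Reactants: 16 (2R,3R,4Z)-3-hydroperoxy-2-methyl-5-(trimethylsilyl)pent-4-en-1-ol; 6 4-(2,6,6-trimethylcyclohex-1-en-1-yl)but-3-yn-2-one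
Product: 17 (3RS,6R,7R)-3,6-dimethyl-3-[(2,6,6-trimethylcyclohex-1-en-1-yl)ethynyl]-7-[(Z)-2-(trimethylsilyl)ethenyl]-1,2,4-trioxepane
Conditions: CSA (0.1 equiv), MgSO4, CH2Cl2, 0 °C → rt
Reagents that add atoms: none
Why: Acid-catalysed condensation of a 3-hydroperoxy alkanol with a ketone to a 1,2,4-trioxepane (peroxyhemiketal formation, then ring closure by the hydroxyl), in which the ketal centre forms as a mixture of epimers that is of no consequence.

Step 9
Reactants: 17 (3RS,6R,7R)-3,6-dimethyl-3-[(2,6,6-trimethylcyclohex-1-en-1-yl)ethynyl]-7-[(Z)-2-(trimethylsilyl)ethenyl]-1,2,4-trioxepane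
Product: 20 (2R)-2-[(3S,6R)-6-methyl-6-[(2,6,6-trimethylcyclohex-1-en-1-yl)ethynyl]-3,6-dihydro-1,2-dioxin-3-yl]propan-1-ol, via peroxycarbenium triflate 18 (not isolated), via silyl ether 19 (not isolated)
Conditions: TMSOTf (0.3 equiv), 2,6-di-tert-butyl-4-methylpyridine (0.5 equiv), CH2Cl2, −78 → −40 °C; then K2CO3, MeOH, 0 °C
Reagents that add atoms: none
Why: Proposed new method: TMSOTf should silylate the more basic ether oxygen of the cyclic peroxyketal and open the seven-membered ring to the alkynyl-stabilised peroxycarbenium ion, whose carbon is then attacked by the silicon-bearing carbon of the (Z)-vinylsilane; loss of the silyl group to triflate regenerates TMSOTf, so the net change is an isomerisation with silyl transfer from carbon to oxygen. The closest known reaction types are the Lewis-acid ionisation of peroxyketals to peroxycarbenium ions with intramolecular capture by allylsilanes, and the (Z)-vinylsilane-terminated oxocarbenium cyclisation (silyl-Prins) that gives 5,6-dihydro-2H-pyrans. The 1,2-dioxane ring closes in the 6-endo-trig mode with respect to the vinylsilane, the only mode that places the developing positive charge β to silicon. The new stereocentre C6 should be set in a chair-like transition state with the C3 side chain pseudoequatorial, the slim alkynyl group syn to the peroxide oxygen (pseudoaxial) and the methyl group anti (pseudoequatorial), which places the alkynyl arm cis to the C3 substituent as the target requires. Both ketal epimers of 17 give the same planar cation, so the step is stereoconvergent; it needs ionisation at the ether C–O bond and not at the C–OO bond (secured by the higher basicity of the ether oxygen) and ipso attack and not exo attack (secured by silicon). The silyl helper leaves within the step, and the alkyne and ring alkene are removed in step 10.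

Step 10
Reactants: 20 (2R)-2-[(3S,6R)-6-methyl-6-[(2,6,6-trimethylcyclohex-1-en-1-yl)ethynyl]-3,6-dihydro-1,2-dioxin-3-yl]propan-1-ol
Product: 21 (2R)-2-[(3S,6S)-6-methyl-6-[2-(2,6,6-trimethylcyclohex-1-en-1-yl)ethyl]-1,2-dioxan-3-yl]propan-1-ol
Conditions: KO2CN=NCO2K (excess, in portions), AcOH, MeOH/CH2Cl2, 0 °C → rt
Reagents that add atoms: none
Why: Diimide reduction (concerted syn transfer of H2 to C–C π bonds only) should saturate the ring alkene and the alkyne while leaving the O–O bond and the tetrasubstituted cyclohexene untouched.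

Step 11
Reactants: 21 (2R)-2-[(3S,6S)-6-methyl-6-[2-(2,6,6-trimethylcyclohex-1-en-1-yl)ethyl]-1,2-dioxan-3-yl]propan-1-ol
Product: 23 (2S)-2-[(3S,6S)-6-methyl-6-[2-(2,6,6-trimethylcyclohex-1-en-1-yl)ethyl]-1,2-dioxan-3-yl]propanoic acid, via aldehyde 22 (not isolated)
Conditions: TEMPO (0.2 equiv), PhI(OAc)2 (2.5 equiv), MeCN/aq. pH 7 buffer, rt
Reagents that add atoms: water, O
Why: Oxoammonium-mediated oxidation in aqueous acetonitrile should take the primary alcohol through the aldehyde hydrate to the acid under near-neutral conditions that spare the peroxide, the alkene and the α-stereocentre.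

Step 12
Reactants: 23 (2S)-2-[(3S,6S)-6-methyl-6-[2-(2,6,6-trimethylcyclohex-1-en-1-yl)ethyl]-1,2-dioxan-3-yl]propanoic acid
Product: 24 methyl (2S)-2-[(3S,6S)-6-methyl-6-[2-(2,6,6-trimethylcyclohex-1-en-1-yl)ethyl]-1,2-dioxan-3-yl]propanoate
Conditions: CH2N2, Et2O, 0 °C
Reagents that add atoms: diazomethane, C=[N+]=[N-]
Why: O-Methylation of the acid with diazomethane is neutral, so the base-sensitive β-peroxy ester is not exposed to an E1cB-type ring opening.

Step 13
Reactants: 24 methyl (2S)-2-[(3S,6S)-6-methyl-6-[2-(2,6,6-trimethylcyclohex-1-en-1-yl)ethyl]-1,2-dioxan-3-yl]propanoate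
Product: 27 Diacarperoxide B (methyl (2S)-2-[(3S,6R)-6-(4,4-dimethyl-3,8-dioxononyl)-6-methyl-1,2-dioxan-3-yl]propanoate), via methoxy hydroperoxide 25 (not isolated), via regioisomeric methoxy hydroperoxide 26 (not isolated)
Conditions: O3, CH2Cl2/MeOH, −78 °C; then Me2S, −78 °C → rt
Reagents that add atoms: ozone, [O-][O+]=O
Why: Ozonolysis of the electron-rich tetrasubstituted alkene, the only C=C bond left, followed by Me2S reduction of the trapped carbonyl oxides should unveil both side-chain ketones, a dialkyl peroxide being inert to ozone and to Me2S.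

**Compound list**

1 | β-cyclocitral (2,6,6-trimethylcyclohex-1-ene-1-carbaldehyde) | O=CC1=C(C)CCCC1(C)C | starting material
2 | 2-(2,2-dibromoethenyl)-1,3,3-trimethylcyclohex-1-ene | BrC(Br)=CC1=C(C)CCCC1(C)C | intermediate
3 | N-methoxy-N-methylacetamide | CC(=O)N(C)OC | starting material
4 | lithium (2,6,6-trimethylcyclohex-1-en-1-yl)acetylide | [Li]C#CC1=C(C)CCCC1(C)C | intermediate
5 | lithium 2-[methoxy(methyl)amino]-4-(2,6,6-trimethylcyclohex-1-en-1-yl)but-3-yn-2-olate | CC(O[Li])(N(C)OC)C#CC1=C(C)CCCC1(C)C | intermediate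
6 | 4-(2,6,6-trimethylcyclohex-1-en-1-yl)but-3-yn-2-one | CC(=O)C#CC1=C(C)CCCC1(C)C | intermediate
7 | (S)-4-benzyl-3-propanoyl-1,3-oxazolidin-2-one | CCC(=O)N1C(=O)OC[C@@H]1Cc1ccccc1 | starting material
8 | 3-(trimethylsilyl)prop-2-ynal | O=CC#C[Si](C)(C)C | starting material
9 | (Z)-dibutylboron enolate of 7 | C/C=C(\OB(CCCC)CCCC)N1C(=O)OC[C@@H]1Cc1ccccc1 | intermediate
10 | O-dibutylboryl derivative of 11 (boron aldolate) | O=C(N1C(=O)OC[C@@H]1Cc1ccccc1)[C@@H](C)[C@H](OB(CCCC)CCCC)C#C[Si](C)(C)C | intermediate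
11 | (S)-4-benzyl-3-[(2S,3S)-3-hydroxy-2-methyl-5-(trimethylsilyl)pent-4-ynoyl]-1,3-oxazolidin-2-one | O=C(N1C(=O)OC[C@@H]1Cc1ccccc1)[C@@H](C)[C@H](O)C#C[Si](C)(C)C | intermediate
12 | (2R,3S)-2-methyl-5-(trimethylsilyl)pent-4-yne-1,3-diol | OC[C@@H](C)[C@H](O)C#C[Si](C)(C)C | intermediate
13 | (2R,3S,4Z)-2-methyl-5-(trimethylsilyl)pent-4-ene-1,3-diol | OC[C@@H](C)[C@H](O)/C=C\[Si](C)(C)C | intermediate
14 | (2R,3S,4Z)-3-hydroxy-2-methyl-5-(trimethylsilyl)pent-4-en-1-yl 4-methylbenzenesulfonate | Cc1ccc(cc1)S(=O)(=O)OC[C@@H](C)[C@H](O)/C=C\[Si](C)(C)C | intermediate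
15 | (2S,3R)-3-methyl-2-[(Z)-2-(trimethylsilyl)ethenyl]oxetane | C1[C@@H](C)[C@H](O1)/C=C\[Si](C)(C)C | intermediate
16 | (2R,3R,4Z)-3-hydroperoxy-2-methyl-5-(trimethylsilyl)pent-4-en-1-ol | OC[C@@H](C)[C@@H](OO)/C=C\[Si](C)(C)C | intermediate
17 | (3RS,6R,7R)-3,6-dimethyl-3-[(2,6,6-trimethylcyclohex-1-en-1-yl)ethynyl]-7-[(Z)-2-(trimethylsilyl)ethenyl]-1,2,4-trioxepane | C1[C@@H](C)[C@H](/C=C\[Si](C)(C)C)OOC(C)(C#CC2=C(C)CCCC2(C)C)O1 | intermediate
18 | {[(2R,3R,4Z)-2-methyl-5-(trimethylsilyl)-1-(trimethylsilyloxy)pent-4-en-3-yl]oxy}[4-(2,6,6-trimethylcyclohex-1-en-1-yl)but-3-yn-2-ylidene]oxonium trifluoromethanesulfonate | C[Si](C)(C)OC[C@@H](C)[C@@H](O[O+]=C(C)C#CC1=C(C)CCCC1(C)C)/C=C\[Si](C)(C)C.[O-]S(=O)(=O)C(F)(F)F | intermediate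
19 | trimethyl{(2R)-2-[(3S,6R)-6-methyl-6-[(2,6,6-trimethylcyclohex-1-en-1-yl)ethynyl]-3,6-dihydro-1,2-dioxin-3-yl]propoxy}silane | C[Si](C)(C)OC[C@@H](C)[C@@H]1C=C[C@](C)(C#CC2=C(C)CCCC2(C)C)OO1 | intermediate
20 | (2R)-2-[(3S,6R)-6-methyl-6-[(2,6,6-trimethylcyclohex-1-en-1-yl)ethynyl]-3,6-dihydro-1,2-dioxin-3-yl]propan-1-ol | OC[C@@H](C)[C@@H]1C=C[C@](C)(C#CC2=C(C)CCCC2(C)C)OO1 | intermediate
21 | (2R)-2-[(3S,6S)-6-methyl-6-[2-(2,6,6-trimethylcyclohex-1-en-1-yl)ethyl]-1,2-dioxan-3-yl]propan-1-ol | OC[C@@H](C)[C@@H]1CC[C@](C)(CCC2=C(C)CCCC2(C)C)OO1 | intermediate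
22 | (2S)-2-[(3S,6S)-6-methyl-6-[2-(2,6,6-trimethylcyclohex-1-en-1-yl)ethyl]-1,2-dioxan-3-yl]propanal | O=C[C@@H](C)[C@@H]1CC[C@](C)(CCC2=C(C)CCCC2(C)C)OO1 | intermediate
23 | (2S)-2-[(3S,6S)-6-methyl-6-[2-(2,6,6-trimethylcyclohex-1-en-1-yl)ethyl]-1,2-dioxan-3-yl]propanoic acid | OC(=O)[C@@H](C)[C@@H]1CC[C@](C)(CCC2=C(C)CCCC2(C)C)OO1 | intermediate
24 | methyl (2S)-2-[(3S,6S)-6-methyl-6-[2-(2,6,6-trimethylcyclohex-1-en-1-yl)ethyl]-1,2-dioxan-3-yl]propanoate | COC(=O)[C@@H](C)[C@@H]1CC[C@](C)(CCC2=C(C)CCCC2(C)C)OO1 | intermediate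
25 | methyl (2S)-2-[(3S,6R)-6-(8-hydroperoxy-8-methoxy-4,4-dimethyl-3-oxononyl)-6-methyl-1,2-dioxan-3-yl]propanoate | COC(=O)[C@@H](C)[C@@H]1CC[C@](C)(CCC(=O)C(C)(C)CCCC(C)(OC)OO)OO1 | intermediate
26 | methyl (2S)-2-[(3S,6R)-6-(3-hydroperoxy-3-methoxy-4,4-dimethyl-8-oxononyl)-6-methyl-1,2-dioxan-3-yl]propanoate | COC(=O)[C@@H](C)[C@@H]1CC[C@](C)(CCC(OC)(OO)C(C)(C)CCCC(C)=O)OO1 | intermediate
27 | Diacarperoxide B, methyl (2S)-2-[(3S,6R)-6-(4,4-dimethyl-3,8-dioxononyl)-6-methyl-1,2-dioxan-3-yl]propanoate | COC(=O)[C@@H](C)[C@@H]1CC[C@](C)(CCC(=O)C(C)(C)CCCC(C)=O)OO1 | target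

**Step count and risks**

Total step count: 13. Longest linear sequence: 11 steps (steps 3 to 13); the ynone branch (steps 1 and 2) joins at step 8.

1. Step 9 (the proposed ring contraction). What may go wrong:
   - ionisation at the peroxide-side C–O bond instead of the ether C–O bond;
   - re-closure of the seven-membered ring outrunning C–C bond formation;
   - poor facial selectivity at C6, since the syn preference of the alkynyl group is opposed by its smaller gauche demand next to silicon.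

   Fallback with known chemistry, setting out from 12 and coming back at 21: the same C5–C6 bond is made by acetylide addition and the ring is closed at O–C3 instead. Compound 12 is C-desilylated (K2CO3, MeOH) to (2R,3S)-2-methylpent-4-yne-1,3-diol F1 and silylated at the primary hydroxyl (TBDPSCl, imidazole) to (2R,3S)-1-[(tert-butyldiphenylsilyl)oxy]-2-methylpent-4-yn-3-ol F2. Its dianion (n-BuLi, 2 equiv) adds to commercial dihydro-β-ionone to give (2R,3S,6RS)-1-[(tert-butyldiphenylsilyl)oxy]-2,6-dimethyl-8-(2,6,6-trimethylcyclohex-1-en-1-yl)oct-4-yne-3,6-diol F3. Hydrogenation of the alkyne (H2, PtO2, EtOAc) gives (2R,3R,6RS)-1-[(tert-butyldiphenylsilyl)oxy]-2,6-dimethyl-8-(2,6,6-trimethylcyclohex-1-en-1-yl)octane-3,6-diol F4, and selective mesylation of the secondary hydroxyl (MsCl, Et3N) gives (2R,3R,6RS)-1-[(tert-butyldiphenylsilyl)oxy]-6-hydroxy-2,6-dimethyl-8-(2,6,6-trimethylcyclohex-1-en-1-yl)octan-3-yl methanesulfonate F5. Perhydrolysis of the tertiary alcohol (50% H2O2, cat. H2SO4) gives (2R,3R,6RS)-1-[(tert-butyldiphenylsilyl)oxy]-6-hydroperoxy-2,6-dimethyl-8-(2,6,6-trimethylcyclohex-1-en-1-yl)octan-3-yl methanesulfonate F6. KOtBu in THF then closes the 1,2-dioxane by intramolecular SN2 displacement with inversion at C3; after chromatographic separation of the C6 epimers this gives tert-butyl{(2R)-2-[(3S,6S)-6-methyl-6-[2-(2,6,6-trimethylcyclohex-1-en-1-yl)ethyl]-1,2-dioxan-3-yl]propoxy}diphenylsilane F7, and TBAF/AcOH gives 21. This path has no control at C6 but rests on precedented steps only.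

2. Step 7 (oxetane perhydrolysis). What may go wrong:
   - ionisation of the allylic C–O bond to a free allyl cation, with loss of configurational integrity at C3;
   - attack at the primary carbon or at the silicon-bearing terminus;
   - protodesilylation of the vinylsilane.

   Fallback, setting out from 13 and coming back at 16: the primary hydroxyl is silylated (TBSCl, imidazole) to (2R,3S,4Z)-1-[(tert-butyldimethylsilyl)oxy]-2-methyl-5-(trimethylsilyl)pent-4-en-3-ol F8. The secondary hydroxyl is mesylated at −40 °C (MsCl, Et3N) to (2R,3S,4Z)-1-[(tert-butyldimethylsilyl)oxy]-2-methyl-5-(trimethylsilyl)pent-4-en-3-yl methanesulfonate F9. Displacement with anhydrous H2O2 in Et2O at −78 °C with inversion gives tert-butyl{[(2R,3R,4Z)-3-hydroperoxy-2-methyl-5-(trimethylsilyl)pent-4-en-1-yl]oxy}dimethylsilane F10, and HF·pyridine then gives 16.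

3. Step 8 (trioxepane formation). What may go wrong:
   - an unfavourable peroxyketalisation equilibrium with the conjugated ketone;
   - conjugate addition of the hydroperoxide to the ynone;
   - acid-induced Hock-type cleavage of the allylic hydroperoxide.

   Fallback, setting out from 16 and coming back at 17: 16 is bis-silylated (TMSCl, Et3N) to trimethyl{[(2R,3R,4Z)-2-methyl-5-(trimethylsilyl)-3-[(trimethylsilyl)peroxy]pent-4-en-1-yl]oxy}silane F11. F11 is condensed with 6 under TMSOTf catalysis at −78 °C (silyl-transfer ketalisation driven by siloxane formation) to give 17 without a free hydroperoxide or a protic acid.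

Further compounds
F1 | step 9 | (2R,3S)-2-methylpent-4-yne-1,3-diol | OC[C@@H](C)[C@H](O)C#C
F2 | step 9 | (2R,3S)-1-[(tert-butyldiphenylsilyl)oxy]-2-methylpent-4-yn-3-ol | CC(C)(C)[Si](OC[C@@H](C)[C@H](O)C#C)(c1ccccc1)c1ccccc1
F3 | step 9 | (2R,3S,6RS)-1-[(tert-butyldiphenylsilyl)oxy]-2,6-dimethyl-8-(2,6,6-trimethylcyclohex-1-en-1-yl)oct-4-yne-3,6-diol | CC(C)(C)[Si](OC[C@@H](C)[C@H](O)C#CC(C)(O)CCC1=C(C)CCCC1(C)C)(c1ccccc1)c1ccccc1
F4 | step 9 | (2R,3R,6RS)-1-[(tert-butyldiphenylsilyl)oxy]-2,6-dimethyl-8-(2,6,6-trimethylcyclohex-1-en-1-yl)octane-3,6-diol | CC(C)(C)[Si](OC[C@@H](C)[C@H](O)CCC(C)(O)CCC1=C(C)CCCC1(C)C)(c1ccccc1)c1ccccc1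
F5 | step 9 | (2R,3R,6RS)-1-[(tert-butyldiphenylsilyl)oxy]-6-hydroxy-2,6-dimethyl-8-(2,6,6-trimethylcyclohex-1-en-1-yl)octan-3-yl methanesulfonate | CC(C)(C)[Si](OC[C@@H](C)[C@H](OS(C)(=O)=O)CCC(C)(O)CCC1=C(C)CCCC1(C)C)(c1ccccc1)c1ccccc1
F6 | step 9 | (2R,3R,6RS)-1-[(tert-butyldiphenylsilyl)oxy]-6-hydroperoxy-2,6-dimethyl-8-(2,6,6-trimethylcyclohex-1-en-1-yl)octan-3-yl methanesulfonate | CC(C)(C)[Si](OC[C@@H](C)[C@H](OS(C)(=O)=O)CCC(C)(OO)CCC1=C(C)CCCC1(C)C)(c1ccccc1)c1ccccc1
F7 | step 9 | tert-butyl{(2R)-2-[(3S,6S)-6-methyl-6-[2-(2,6,6-trimethylcyclohex-1-en-1-yl)ethyl]-1,2-dioxan-3-yl]propoxy}diphenylsilane | CC(C)(C)[Si](OC[C@@H](C)[C@@H]1CC[C@](C)(CCC2=C(C)CCCC2(C)C)OO1)(c1ccccc1)c1ccccc1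
F8 | step 7 | (2R,3S,4Z)-1-[(tert-butyldimethylsilyl)oxy]-2-methyl-5-(trimethylsilyl)pent-4-en-3-ol | CC(C)(C)[Si](C)(C)OC[C@@H](C)[C@H](O)/C=C\[Si](C)(C)C
F9 | step 7 | (2R,3S,4Z)-1-[(tert-butyldimethylsilyl)oxy]-2-methyl-5-(trimethylsilyl)pent-4-en-3-yl methanesulfonate | CC(C)(C)[Si](C)(C)OC[C@@H](C)[C@H](OS(C)(=O)=O)/C=C\[Si](C)(C)C
F10 | step 7 | tert-butyl{[(2R,3R,4Z)-3-hydroperoxy-2-methyl-5-(trimethylsilyl)pent-4-en-1-yl]oxy}dimethylsilane | CC(C)(C)[Si](C)(C)OC[C@@H](C)[C@@H](OO)/C=C\[Si](C)(C)C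
F11 | step 8 | trimethyl{[(2R,3R,4Z)-2-methyl-5-(trimethylsilyl)-3-[(trimethylsilyl)peroxy]pent-4-en-1-yl]oxy}silane | C[Si](C)(C)OC[C@@H](C)[C@@H](OO[Si](C)(C)C)/C=C\[Si](C)(C)C
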